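The earlier runs and the new flask are simulated for substances that don't exist, and the scatter is random.

At 10.0 d the ash run, charged with more D, keeps more D than oak, 13.8 % against 10.7 %, yet it also holds more L, 67.9 % against 66.8 %. So should the next flask get more E than the recipe gives?

| setting | oak | ash | flask |
|---|---|---|---|
| D | 0.42 M | 0.63 M | 0.84 M |
| E | 1.7 M | 1.7 M | 1.70 M |
| Z | 1.68 M | 1.68 M | 1.68 M |
| remark | run made earlier | run made earlier |  |
| time |  |  | 10 d |

- oak (time / d: L / %, G / %, D / %): 1.25: 24.9, 3.2, 72.1; 4.00: 51.4, 8.2, 38.5; 6.00: 60.3, 9.7, 25.0; 10.0: 66.8, 10.2, 10.7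
- ash (time / d: L / %, G / %, D / %): 2.50: 39.2, 4.3, 54.5; 5.00: 56.2, 7.9, 33.1; 8.00: 65.8, 8.6, 19.4; 10.0: 67.9, 7.8, 13.8

(standard deviation of a reading: 0.3 percentage points)

- equivalents of E to D, everything else as given, that leave most L at 10 d
- the amount of L then, in percent of the D charged
- the amount of L with the amounts as given

- the numbers in the tables scatter by 0.3 percentage points (one standard deviation)
- a reading or a percentage of G counts all its forms, free or not

We measure progress by exposure θ, the logarithm of D charged over D left. D is taken to react with E, so θ is k times the time-mean of [E] times the time: a pseudo-first-order decay with the falling [E] replaced by its mean. We charge one E to each L and two to every other D lost. The first oak reading, with the mean of its two end values of [E], gives the constant k = 0.160 L mol⁻¹ d⁻¹.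

How far does that mean mislead over the whole run? The time-mean comes from θ and k, and the ratio shows the error. For the flask we continue the ratio and the E used per D by the equal step in charge.

| Run | θ at the end | Mean of end [E] | Time-mean [E] | Ratio |
|---|---|---|---|---|
| oak | 2.23 | 1.47 M | 1.40 M | 0.953 |
| ash | 1.98 | 1.37 M | 1.24 M | 0.903 |
| flask (our reckoning) | 1.76 | 1.29 M | 1.10 M | 0.852 |

So we expect 17.2 % of D left in the flask. Both runs were still gaining L at their last readings, so in our next flask we raise E until it reaches oak's exposure, the higher of the two read. With E used held fixed, that takes 2.44 equiv. Taking the mean of ash's last slope of L against θ and zero, we expect a gain of 1.5 percentage points.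

The forecast gave 68 % as charged and 68.7 % at 2.4 equiv, saying “The optimum is flat”.

The simulation gives 68.8 % as charged and 70.0 % at 2.48 equiv, a gain of 1.2 points.

    L + E ⇌ Z + G (K = 0.290, k = 0.00460 L mol⁻¹ h⁻¹)
    G → X (k = 0.00710 h⁻¹)
    D + E → Z + L (k = 0.00660 L mol⁻¹ h⁻¹)
    G + E ⇌ Q, settled at all times (K = 0.0890 L mol⁻¹)

At 10.0 d the flask holds 16.5 % of D against our 17.2 %, and L is still made 2.55 times faster than it is used up, each step taken net. In the neighbour charged with 0.68 M of E, which keeps 37 % of it, k and the ratio 0.852 on the mean of the end values leave 53.0 % of D, and that flask holds 52.2 %.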